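**Retrosynthetic overview**

- The route rests on the O1–C8a bond of the pyranone (ring C) of the 4-methoxyphenyl (unprimed) half. C8a is ortho to C4a, which carries the C4 ketone, and meta to the oxygens on C5 and C7, so it can enter as a C–F carbon and that benzene ring needs only two ether oxygens. The ring is closed last, by displacement of fluoride by the enolate oxygen of a 1-(2-fluoroaryl)-1,3-diketone.
- The diketone (C2–C3–C4 unit) comes from a biaryl benzaldehyde by aldol addition of 4′-methoxyacetophenone and oxidation. This avoids a Claisen condensation on a hindered acetophenone.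
- The hindered C8–C6″ biaryl bond is made by Suzuki–Miyaura coupling of a 6-borylated, protected apigenin with 4,6-bis(benzyloxy)-3-bromo-2-fluorobenzaldehyde, in which the formyl group is already in place.
- The fluoro ring comes from 1,3,5-trifluorobenzene (double SNAr, Vilsmeier formylation, bromination). The double-primed flavone is bought intact as apigenin (benzylation, 6-iodination, 5-O-methylation, borylation).
- Ring order: rings A, B and C of the double-primed half are purchased; the only ring formed is the unprimed pyranone (step 11); BCl3 then removes four benzyl groups and the chelated 5″-methyl group.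

Key step: step 11

Assumption: the target is drawn without a descriptor for the C8–C6″ axis, so it is made as the racemate about that axis; compounds 13–20 are likewise racemic, and 17 is a mixture of diastereomers at its carbinol carbon.

**Route**

Step 1
Reactants: 1 1,3,5-trifluorobenzene
Product: 3 1,3-bis(benzyloxy)-5-fluorobenzene, via 1-benzyloxy-3,5-difluorobenzene 2 (not isolated)
Conditions: BnOH (2.2 equiv), NaH, NMP, 0 °C then 100 °C
Reagents that add atoms: benzyl alcohol, OCc1ccccc1
Why: Twofold nucleophilic aromatic substitution; each fluorine of 1 is activated inductively by two meta fluorines, the second displacement on 2 still has one, and the third is the slowest, so 2.2 equiv of alkoxide should stop at the bis-ether.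

Step 2
Reactants: 3 1,3-bis(benzyloxy)-5-fluorobenzene
Product: 5 2,4-bis(benzyloxy)-6-fluorobenzaldehyde, via aryl iminium dichlorophosphate 4 (not isolated)
Conditions: POCl3, DMF, 0 → 80 °C; then H2O, 50 °C
Reagents that add atoms: N,N-dimethylformamide, CN(C)C=O; water, O
Why: Vilsmeier–Haack formylation of a resorcinol diether; the two equivalent CH positions next to fluorine are each para to one benzyloxy group, whereas the CH between the two ethers is flanked on both sides, so the 6-fluoro aldehyde should predominate, any symmetrical 2,6-bis(benzyloxy)-4-fluoro isomer being removed by crystallisation, and benzyl ethers tolerate POCl3/DMF.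

Step 3
Reactants: 5 2,4-bis(benzyloxy)-6-fluorobenzaldehyde
Product: 6 4,6-bis(benzyloxy)-3-bromo-2-fluorobenzaldehyde
Conditions: NBS, MeCN, 0 °C → rt, dark
Reagents that add atoms: N-bromosuccinimide, O=C1CCC(=O)N1Br
Why: Electrophilic aromatic bromination; the CH between fluorine and benzyloxy is para to the second ether, like the position brominated in 2,4-dialkoxybenzaldehydes, while the other CH is ortho to both ethers and shielded by them, and the surviving ring proton, para to fluorine, should show only a small H–F coupling, which lets the regiochemistry be checked.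

Step 4
Reactants: 7 apigenin
Product: 9 7,4′-di-O-benzylapigenin (7-benzyloxy-2-(4-benzyloxyphenyl)-5-hydroxy-4H-chromen-4-one), via 7-O-benzylapigenin 8 (not isolated)
Conditions: BnBr (2.2 equiv), K2CO3, DMF, rt
Reagents that add atoms: benzyl bromide, BrCc1ccccc1
Why: Williamson etherification; the 5-OH is hydrogen-bonded to the C4 carbonyl and is the least nucleophilic, so the 7- and 4′-hydroxyls are alkylated selectively.

Step 5
Reactants: 9 7,4′-di-O-benzylapigenin
Product: 10 7-benzyloxy-2-(4-benzyloxyphenyl)-5-hydroxy-6-iodo-4H-chromen-4-one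
Conditions: BnNMe3 ICl2, CaCO3, CH2Cl2–MeOH, rt
Reagents that add atoms: benzyltrimethylammonium dichloroiodate, C[N+](C)(C)Cc1ccccc1.Cl[I-]Cl
Why: Electrophilic aromatic iodination directed by the free chelated phenol; dichloroiodate reagents iodinate 5-hydroxy-7-alkoxyflavones ortho to the 5-OH at C6 and not at C8, and CaCO3 takes up the HCl.

Step 6
Reactants: 10 7-benzyloxy-2-(4-benzyloxyphenyl)-5-hydroxy-6-iodo-4H-chromen-4-one
Product: 11 7-benzyloxy-2-(4-benzyloxyphenyl)-6-iodo-5-methoxy-4H-chromen-4-one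
Conditions: Me2SO4, K2CO3, acetone, reflux
Reagents that add atoms: dimethyl sulfate, COS(=O)(=O)OC
Why: Williamson O-methylation; the hydrogen-bonded, iodine-flanked 5-OH needs the small, reactive dimethyl sulfate at reflux, and capping it keeps a free phenoxide out of the palladium steps.

Step 7
Reactants: 11 7-benzyloxy-2-(4-benzyloxyphenyl)-6-iodo-5-methoxy-4H-chromen-4-one
Product: 12 7-benzyloxy-2-(4-benzyloxyphenyl)-5-methoxy-6-(4,4,5,5-tetramethyl-1,3,2-dioxaborolan-2-yl)-4H-chromen-4-one
Conditions: pinacolborane, Et3N, PdCl2(MeCN)2 (cat.), SPhos, 1,4-dioxane, 80 °C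
Reagents that add atoms: pinacolborane, CC1(C)OBOC1(C)C
Why: Palladium-catalysed borylation of an aryl iodide with pinacolborane (Masuda-type Miyaura borylation); the SPhos-ligated catalyst is the system used for ortho,ortho-disubstituted electron-rich aryl halides, and the flavone carbonyl is inert to pinacolborane without a hydroboration catalyst.

Step 8
Reactants: 6 4,6-bis(benzyloxy)-3-bromo-2-fluorobenzaldehyde (1.3 equiv); 12 the flavone 6-boronate
Product: 13 4,6-bis(benzyloxy)-3-[7-benzyloxy-2-(4-benzyloxyphenyl)-5-methoxy-4-oxo-4H-chromen-6-yl]-2-fluorobenzaldehyde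
Conditions: Pd(OAc)2 (cat.), SPhos, K3PO4, toluene–H2O, 100 °C
Reagents that add atoms: none
Why: Suzuki–Miyaura coupling to a four-fold ortho-substituted biaryl; SPhos-ligated zerovalent palladium inserts into a C–Br bond flanked only by the small fluorine and one ether and is the ligand class that couples 2,6-dialkoxyaryl boron reagents, while the aldehyde and the C–F bond are untouched.

Step 9
Reactants: 13 the biaryl aldehyde; 14 4′-methoxyacetophenone
Product: 17 3-{4,6-bis(benzyloxy)-3-[7-benzyloxy-2-(4-benzyloxyphenyl)-5-methoxy-4-oxo-4H-chromen-6-yl]-2-fluorophenyl}-3-hydroxy-1-(4-methoxyphenyl)propan-1-one (mixture of diastereomers), via lithium enolate 15 (not isolated), via lithium aldolate 16 (not isolated)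
Conditions: 14, LiN(i-Pr)2, THF, −78 °C; then 13, −78 °C; AcOH
Reagents that add atoms: none
Why: Aldol addition of a preformed lithium enolate to the aldehyde at −78 °C, where the vinylogous-ester carbonyl of the flavone does not compete; the carbinol centre forms without control and is removed by oxidation in step 10.

Step 10
Reactants: 17 the β-hydroxy ketone
Product: 18 1-{4,6-bis(benzyloxy)-3-[7-benzyloxy-2-(4-benzyloxyphenyl)-5-methoxy-4-oxo-4H-chromen-6-yl]-2-fluorophenyl}-3-(4-methoxyphenyl)propane-1,3-dione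
Conditions: IBX, EtOAc, 75 °C
Reagents that add atoms: none
Why: IBX oxidation of a β-hydroxy ketone to the 1,3-diketone, a pentavalent-iodine alcohol oxidation that stops at the diketone and leaves the benzyl ethers and the flavone untouched.

Step 11
Reactants: 18 the 2-fluoroaryl 1,3-diketone
Product: 20 5,7-bis(benzyloxy)-8-[7-benzyloxy-2-(4-benzyloxyphenyl)-5-methoxy-4-oxo-4H-chromen-6-yl]-2-(4-methoxyphenyl)-4H-chromen-4-one, via potassium enolate 19 (not isolated)
Conditions: K2CO3, DMF, 90 °C
Reagents that add atoms: none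
Why: K2CO3 deprotonates the diketone CH2 and the oxygen of the chelated Z-enolate on the anisyl-bearing carbon (future C2) adds to C8a ipso to fluorine, giving a Meisenheimer anion delocalised onto C4a and the C4 carbonyl, from which fluoride is expelled. The closest known reaction type is the base-mediated intramolecular O-arylation of 1-(2-fluoroaryl)-1,3-diketones to flavones and chromones. The pyranone of the unprimed half closes by 6-exo-trig attack on the aromatic carbon followed by elimination, forming the O1–C8a bond. No stereocentre is created, and the C8–C6″ axis, already present in 18, is carried through as the racemate. The step needs O- over C-arylation and a single site of closure: only the distal enolate oxygen reaches C8a through a six-membered transition state (C3 or the proximal oxygen would form four-membered rings), and the one leaving group fixes the 8-aryl pattern. The benzyloxy groups on C5 and C7 are meta to C8a and do not donate into it, while the ortho C4 carbonyl accepts the charge.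

Step 12
Reactants: 20 the protected biflavone
Product: 21 5,7-dihydroxy-8-[5,7-dihydroxy-2-(4-hydroxyphenyl)-4-oxo-4H-chromen-6-yl]-2-(4-methoxyphenyl)-4H-chromen-4-one (target)
Conditions: BCl3 (excess), C6HMe5, CH2Cl2, −78 °C → rt; then H2O
Reagents that add atoms: none
Why: Lewis-acid ether cleavage; BCl3 with pentamethylbenzene as a non-basic benzyl-cation scavenger removes aryl benzyl ethers at low temperature without C-benzylation of the phloroglucinol rings, and on warming BCl3 chelated between the C4″ carbonyl and the 5″-oxygen cleaves that peri methyl ether, whereas the unchelated 4′-methoxyl is stable to BCl3; water hydrolyses the boron aryloxides.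

**Compound list**

1 | 1,3,5-trifluorobenzene | Fc1cc(F)cc(F)c1 | starting material
2 | 1-benzyloxy-3,5-difluorobenzene | Fc1cc(F)cc(OCc2ccccc2)c1 | intermediate
3 | 1,3-bis(benzyloxy)-5-fluorobenzene | Fc1cc(OCc2ccccc2)cc(OCc2ccccc2)c1 | intermediate
4 | N-{[2,4-bis(benzyloxy)-6-fluorophenyl]methylidene}-N-methylmethanaminium dichlorophosphate | C[N+](C)=Cc1c(F)cc(OCc2ccccc2)cc1OCc1ccccc1.[O-]P(=O)(Cl)Cl | intermediate
5 | 2,4-bis(benzyloxy)-6-fluorobenzaldehyde | O=Cc1c(F)cc(OCc2ccccc2)cc1OCc1ccccc1 | intermediate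
6 | 4,6-bis(benzyloxy)-3-bromo-2-fluorobenzaldehyde | O=Cc1c(F)c(Br)c(OCc2ccccc2)cc1OCc1ccccc1 | intermediate
7 | apigenin | O=c1cc(-c2ccc(O)cc2)oc2cc(O)cc(O)c12 | starting material
8 | 7-O-benzylapigenin | O=c1cc(-c2ccc(O)cc2)oc2cc(OCc3ccccc3)cc(O)c12 | intermediate
9 | 7,4′-di-O-benzylapigenin | O=c1cc(-c2ccc(OCc3ccccc3)cc2)oc2cc(OCc3ccccc3)cc(O)c12 | intermediate
10 | 7-benzyloxy-2-(4-benzyloxyphenyl)-5-hydroxy-6-iodo-4H-chromen-4-one | O=c1cc(-c2ccc(OCc3ccccc3)cc2)oc2cc(OCc3ccccc3)c(I)c(O)c12 | intermediate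
11 | 7-benzyloxy-2-(4-benzyloxyphenyl)-6-iodo-5-methoxy-4H-chromen-4-one | COc1c(I)c(OCc2ccccc2)cc2oc(-c3ccc(OCc4ccccc4)cc3)cc(=O)c12 | intermediate
12 | 7-benzyloxy-2-(4-benzyloxyphenyl)-5-methoxy-6-(4,4,5,5-tetramethyl-1,3,2-dioxaborolan-2-yl)-4H-chromen-4-one | COc1c(B2OC(C)(C)C(C)(C)O2)c(OCc2ccccc2)cc2oc(-c3ccc(OCc4ccccc4)cc3)cc(=O)c12 | intermediate
13 | 4,6-bis(benzyloxy)-3-[7-benzyloxy-2-(4-benzyloxyphenyl)-5-methoxy-4-oxo-4H-chromen-6-yl]-2-fluorobenzaldehyde (racemic axis) | O=Cc1c(F)c(c(OCc2ccccc2)cc1OCc1ccccc1)-c1c(OCc2ccccc2)cc2oc(-c3ccc(OCc4ccccc4)cc3)cc(=O)c2c1OC | intermediate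
14 | 4′-methoxyacetophenone | COc1ccc(cc1)C(C)=O | starting material
15 | lithium enolate of 4′-methoxyacetophenone | [Li]OC(=C)c1ccc(OC)cc1 | intermediate
16 | lithium aldolate of 17 | COc1ccc(cc1)C(=O)CC(O[Li])c1c(F)c(c(OCc2ccccc2)cc1OCc1ccccc1)-c1c(OCc2ccccc2)cc2oc(-c3ccc(OCc4ccccc4)cc3)cc(=O)c2c1OC | intermediate
17 | 3-{4,6-bis(benzyloxy)-3-[7-benzyloxy-2-(4-benzyloxyphenyl)-5-methoxy-4-oxo-4H-chromen-6-yl]-2-fluorophenyl}-3-hydroxy-1-(4-methoxyphenyl)propan-1-one (mixture of diastereomers) | COc1ccc(cc1)C(=O)CC(O)c1c(F)c(c(OCc2ccccc2)cc1OCc1ccccc1)-c1c(OCc2ccccc2)cc2oc(-c3ccc(OCc4ccccc4)cc3)cc(=O)c2c1OC | intermediate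
18 | 1-{4,6-bis(benzyloxy)-3-[7-benzyloxy-2-(4-benzyloxyphenyl)-5-methoxy-4-oxo-4H-chromen-6-yl]-2-fluorophenyl}-3-(4-methoxyphenyl)propane-1,3-dione | COc1ccc(cc1)C(=O)CC(=O)c1c(F)c(c(OCc2ccccc2)cc1OCc1ccccc1)-c1c(OCc2ccccc2)cc2oc(-c3ccc(OCc4ccccc4)cc3)cc(=O)c2c1OC | intermediate
19 | (Z)-potassium enolate of 18 | COc1ccc(cc1)/C(O[K])=C/C(=O)c1c(F)c(c(OCc2ccccc2)cc1OCc1ccccc1)-c1c(OCc2ccccc2)cc2oc(-c3ccc(OCc4ccccc4)cc3)cc(=O)c2c1OC | intermediate
20 | 5,7-bis(benzyloxy)-8-[7-benzyloxy-2-(4-benzyloxyphenyl)-5-methoxy-4-oxo-4H-chromen-6-yl]-2-(4-methoxyphenyl)-4H-chromen-4-one | COc1ccc(cc1)-c1cc(=O)c2c(OCc3ccccc3)cc(OCc3ccccc3)c(c2o1)-c1c(OCc2ccccc2)cc2oc(-c3ccc(OCc4ccccc4)cc3)cc(=O)c2c1OC | intermediate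
21 | 5,7-dihydroxy-8-[5,7-dihydroxy-2-(4-hydroxyphenyl)-4-oxo-4H-chromen-6-yl]-2-(4-methoxyphenyl)-4H-chromen-4-one (CNP0310322.0) | COc1ccc(-c2cc(=O)c3c(O)cc(O)c(-c4c(O)cc5oc(-c6ccc(O)cc6)cc(=O)c5c4O)c3o2)cc1 | target

**Summary**

Total step count: 12. Longest linear sequence: 9 steps (apigenin 7 to 21, steps 4–12); the fluoro-ring branch (steps 1–3) joins at step 8.

Steps most likely to fail:

1. Step 8 (Suzuki–Miyaura coupling). Transmetalation at a boron flanked by two alkoxy groups may be slower than protodeboronation, and reductive elimination to the four-fold ortho-substituted biaryl may stall. Fallback, setting out from bromide 6 and iodide 11 and returning at 13; it also leaves out step 7. The aldehyde of 6 would be masked with HC(OMe)3, MeOH and catalytic TsOH as 4,6-bis(benzyloxy)-3-bromo-2-fluorobenzaldehyde dimethyl acetal F1. Bromine–lithium exchange (n-BuLi, THF, −78 °C) would give the aryllithium F2, which ZnCl2 would convert at −78 °C into the arylzinc chloride F3. Negishi coupling of F3 with 11 (Pd2(dba)3, RuPhos, THF, 70 °C) would give the biaryl dimethyl acetal F4, and aqueous HCl in THF would release aldehyde 13.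

2. Step 11 (key fluoride displacement). Addition of the enolate oxygen to the electron-rich, doubly flanked C–F carbon may be slow enough for retro-Claisen cleavage of the diketone to take over at the temperature needed. Fallback, setting out from aldehyde 13 and returning at 20; it forms O1–C2 last instead of O1–C8a. The aldehyde-activated fluoride would be displaced intermolecularly with 4-methoxybenzyl alcohol and NaH (DMF, 0 °C) to give 4,6-bis(benzyloxy)-3-(flavon-6-yl)-2-(4-methoxybenzyloxy)benzaldehyde F5. Addition of lithium enolate 15 (THF, −78 °C) would give the lithium aldolate F6 and, after AcOH, the β-hydroxy ketone F7, and IBX in EtOAc would give the 2-(4-methoxybenzyloxy)aryl 1,3-diketone F8. TFA with pentamethylbenzene in CH2Cl2 would remove the 4-methoxybenzyl group to the 2-hydroxyaryl 1,3-diketone F9, which would cyclodehydrate under the same acid (the classical end game of the Baker–Venkataraman flavone synthesis) to 20.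

3. Step 12 (global deprotection). Cleavage of the chelated 5″-methyl ether may remain incomplete, or benzyl cations may alkylate the phloroglucinol rings before they are scavenged. Fallback, setting out from 20 and returning at 21. Hydrogenolysis (H2, Pd on carbon, THF–MeOH, rt) would remove the four benzyl groups without generating benzyl cations and give the 5″-O-methyl ether of the target F10. AlCl3 in MeCN at 60 °C would then cleave only the methyl ether peri to the C4″ carbonyl by chelation and leave the 4′-methoxyl in place, giving 21.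

**Further compounds**

F1 | step 8 | 4,6-bis(benzyloxy)-3-bromo-2-fluorobenzaldehyde dimethyl acetal | COC(OC)c1c(F)c(Br)c(OCc2ccccc2)cc1OCc1ccccc1
F2 | step 8 | [2,4-bis(benzyloxy)-5-(dimethoxymethyl)-6-fluorophenyl]lithium | COC(OC)c1c(F)c([Li])c(OCc2ccccc2)cc1OCc1ccccc1
F3 | step 8 | [2,4-bis(benzyloxy)-5-(dimethoxymethyl)-6-fluorophenyl]zinc chloride | COC(OC)c1c(F)c([Zn]Cl)c(OCc2ccccc2)cc1OCc1ccccc1
F4 | step 8 | dimethyl acetal of 13 | COC(OC)c1c(F)c(c(OCc2ccccc2)cc1OCc1ccccc1)-c1c(OCc2ccccc2)cc2oc(-c3ccc(OCc4ccccc4)cc3)cc(=O)c2c1OC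
F5 | step 11 | 4,6-bis(benzyloxy)-3-[7-benzyloxy-2-(4-benzyloxyphenyl)-5-methoxy-4-oxo-4H-chromen-6-yl]-2-(4-methoxybenzyloxy)benzaldehyde | O=Cc1c(OCc2ccc(OC)cc2)c(c(OCc2ccccc2)cc1OCc1ccccc1)-c1c(OCc2ccccc2)cc2oc(-c3ccc(OCc4ccccc4)cc3)cc(=O)c2c1OC
F6 | step 11 | lithium aldolate of F7 | COc1ccc(cc1)C(=O)CC(O[Li])c1c(OCc2ccc(OC)cc2)c(c(OCc2ccccc2)cc1OCc1ccccc1)-c1c(OCc2ccccc2)cc2oc(-c3ccc(OCc4ccccc4)cc3)cc(=O)c2c1OC
F7 | step 11 | 3-{4,6-bis(benzyloxy)-3-(flavon-6-yl)-2-(4-methoxybenzyloxy)phenyl}-3-hydroxy-1-(4-methoxyphenyl)propan-1-one | COc1ccc(cc1)C(=O)CC(O)c1c(OCc2ccc(OC)cc2)c(c(OCc2ccccc2)cc1OCc1ccccc1)-c1c(OCc2ccccc2)cc2oc(-c3ccc(OCc4ccccc4)cc3)cc(=O)c2c1OC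
F8 | step 11 | 1-{4,6-bis(benzyloxy)-3-(flavon-6-yl)-2-(4-methoxybenzyloxy)phenyl}-3-(4-methoxyphenyl)propane-1,3-dione | COc1ccc(cc1)C(=O)CC(=O)c1c(OCc2ccc(OC)cc2)c(c(OCc2ccccc2)cc1OCc1ccccc1)-c1c(OCc2ccccc2)cc2oc(-c3ccc(OCc4ccccc4)cc3)cc(=O)c2c1OC
F9 | step 11 | 1-{4,6-bis(benzyloxy)-3-(flavon-6-yl)-2-hydroxyphenyl}-3-(4-methoxyphenyl)propane-1,3-dione | COc1ccc(cc1)C(=O)CC(=O)c1c(O)c(c(OCc2ccccc2)cc1OCc1ccccc1)-c1c(OCc2ccccc2)cc2oc(-c3ccc(OCc4ccccc4)cc3)cc(=O)c2c1OC
F10 | step 12 | 5,7-dihydroxy-8-[7-hydroxy-2-(4-hydroxyphenyl)-5-methoxy-4-oxo-4H-chromen-6-yl]-2-(4-methoxyphenyl)-4H-chromen-4-one | COc1ccc(cc1)-c1cc(=O)c2c(O)cc(O)c(c2o1)-c1c(O)cc2oc(-c3ccc(O)cc3)cc(=O)c2c1OC
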